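**Retrosynthetic overview**

1. The strategy rests on the resorcinol ring C1'–C6': every carbon but C4' is substituted (benzofuran-2-yl at C1', prenyl at C2' and C6', oxygen at C3' and C5', meta, with C4'–H between them), which is the pattern a fully substituted vinylketene and a 1-siloxyalkyne deliver.
2. Key disconnection (resorcinol ring, formed last): C3'–C4' and C5'–C6' (ketene–alkyne [2+2]), C6'–C1' (Wolff shift) and C2'–C3' (6π closure) lead back to the acyclic diazo enone 21 and (triisopropylsilyloxy)acetylene 25.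
3. 21 comes from E enone 18 by deacylative diazo transfer at C8, and 18 from tertiary ketol 16 by dehydration (C5=C6).
4. 16 comes from 2-lithiobenzofuran 15 and the symmetrical 1,2-diketone 14, whose two C5 arms are two equivalents of one homoprenyl Grignard reagent added to an oxalyl unit.
5. The benzofuran rings are bought as benzofuran-6-ol; the C7 prenyl group enters by OMOM-directed lithiation with C2 masked by silicon; the end game is fluoride, then mild acid.

Key step: step 9

Assumption: (triisopropylsilyloxy)acetylene is treated as a reagent to be prepared (step 8); the target is achiral, so the only stereochemical element to control is the E geometry of the C5=C6 bond of 18 and 21.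

Abbreviation: Ar = 6-(methoxymethoxy)-7-(3-methylbut-2-enyl)benzofuran-2-yl.

**Route**

Step 1
Reactants: 1 benzofuran-6-ol
Product: 2 6-(methoxymethoxy)benzofuran
Conditions: MOMCl, i-Pr2NEt, CH2Cl2, 0 °C → rt
Reagents that add atoms: chloromethyl methyl ether, COCCl
Why: Williamson-type O-alkylation of the phenol with the reactive α-chloro ether under amine base should cleanly install the acetal that later directs lithiation to C7.

Step 2
Reactants: 2 6-(methoxymethoxy)benzofuran; 3 prenyl bromide
Product: 8 [6-(methoxymethoxy)-7-(3-methylbut-2-enyl)benzofuran-2-yl]trimethylsilane, via 2-lithiobenzofuran 4 (not isolated), via 2-silylbenzofuran 5 (not isolated), via 7-lithio-2-silylbenzofuran 6 (not isolated), via 7-cuprio-2-silylbenzofuran 7 (not isolated)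
Conditions: n-BuLi, THF, –78 °C; Me3SiCl; then s-BuLi, TMEDA, –78 °C; CuBr·SMe2; prenyl bromide, –78 °C → rt
Reagents that add atoms: chlorotrimethylsilane, C[Si](C)(C)Cl
Why: The most acidic hydrogen, C2–H, is lithiated first (4) and capped with silicon (5), so the second lithiation is a directed ortho-metalation at C7 (6), the only position flanked by both the OMOM group and the ring oxygen, and the arylcopper 7 should couple with prenyl bromide at its primary carbon (SN2-type allylation) without allylic transposition.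

Step 3
Reactants: 8 [6-(methoxymethoxy)-7-(3-methylbut-2-enyl)benzofuran-2-yl]trimethylsilane
Product: 9 6-(methoxymethoxy)-7-(3-methylbut-2-enyl)benzofuran
Conditions: Bu4NF·3H2O, THF, rt
Reagents that add atoms: none
Why: Fluoride attacks silicon and the sp2 carbon next to the ring oxygen leaves as a stabilised carbanion that water protonates (protodesilylation), while the MOM acetal and the prenyl group are inert to fluoride.

Step 4
Reactants: 10 5-bromo-2-methylpent-2-ene (2 equiv); 11 1,4-dimethylpiperazine-2,3-dione (1 equiv)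
Product: 14 2,11-dimethyldodeca-2,10-diene-6,7-dione, via Grignard reagent 12 (not isolated), via magnesium diolate 13 (not isolated)
Conditions: 10 (2.1 equiv), Mg (2.2 equiv), THF, 40 °C; then 11 (1 equiv), THF, 0 °C → rt; 1 M aq. HCl, 0 °C
Reagents that add atoms: 5-bromo-2-methylpent-2-ene (the second equivalent of 10, used as Grignard reagent 12), CC(C)=CCCBr
Why: Two equivalents of Grignard reagent 12 are consumed per oxamide, one adding once to each amide carbonyl of the cyclic oxamide (acyl substitution on a bis-amide), because the chelated bis-hemiaminal salt 13 resists further addition until aqueous acid releases the symmetrical α-diketone, whose fourteen carbons are two C6 arms from 10 and the two carbonyl carbons of 11.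

Step 5
Reactants: 9 6-(methoxymethoxy)-7-(3-methylbut-2-enyl)benzofuran; 14 2,11-dimethyldodeca-2,10-diene-6,7-dione
Product: 16 6-Ar-6-hydroxy-2,11-dimethyldodeca-2,10-dien-7-one (racemic), via 2-lithiobenzofuran 15 (not isolated)
Conditions: n-BuLi, THF, –78 °C; then cannulated into 14 (2 equiv), THF, –78 °C; H2O
Reagents that add atoms: none
Why: C2–H is again the most acidic hydrogen, and the sp2 carbanion 15 should undergo 1,2-addition to one of the two equivalent, mutually activated carbonyl groups faster than it enolises them at –78 °C, inverse addition to excess diketone preventing a second addition; the new carbinol centre is racemic and is destroyed in step 6.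

Step 6
Reactants: 16 6-Ar-6-hydroxy-2,11-dimethyldodeca-2,10-dien-7-one
Product: 18 (5E)-6-Ar-2,11-dimethyldodeca-2,5,10-trien-7-one, via sulfamate 17 (not isolated)
Conditions: Burgess reagent (Et3N+SO2N–CO2Me), THF, rt → 50 °C
Reagents that add atoms: none
Why: Burgess dehydration turns the tertiary alcohol into sulfamate 17, which eliminates through a cyclic syn transition state; only C5 carries β-hydrogens, so the regiochemistry is fixed, and the E isomer should predominate because the C4 chain avoids the allylic 1,3-strain it would suffer cis to the acyl group.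

Step 7
Reactants: 18 (5E)-6-Ar-2,11-dimethyldodeca-2,5,10-trien-7-one
Product: 21 (5E)-6-Ar-8-diazo-2,11-dimethyldodeca-2,5,10-trien-7-one, via lithium dienolate 19 (not isolated), via trifluoroacetyl ketone 20 (not isolated)
Conditions: LiN(SiMe3)2, THF, –78 °C; CF3CO2CH2CF3; then MsN3, Et3N, MeCN, rt
Reagents that add atoms: methanesulfonyl azide, CS(=O)(=O)N=[N+]=[N-]
Why: The carbonyl-bound lithium amide should deprotonate kinetically at the α' methylene C8 (the C4 methylene lies trans to the carbonyl across the E double bond and is out of reach), Claisen-type trifluoroacetylation then activates C8, and the sulfonyl azide transfers N2 with loss of the trifluoroacetyl group (detrifluoroacetylative diazo transfer), leaving the E geometry untouched.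

Step 8
Reactants: 22 acetylene
Product: 25 (triisopropylsilyloxy)acetylene, via ethynyllithium 23 (not isolated), via lithium ethynolate 24 (not isolated)
Conditions: n-BuLi, THF, –78 °C; t-BuOOLi (from t-BuOOH and LiN(SiMe3)2), –78 → –25 °C; i-Pr3SiOTf, –78 °C
Reagents that add atoms: tert-butyl hydroperoxide, CC(C)(C)OO; triisopropylsilyl trifluoromethanesulfonate, CC(C)[Si](C(C)C)(C(C)C)OS(=O)(=O)C(F)(F)F
Why: The lithium acetylide attacks the electrophilic oxygen of lithium tert-butyl peroxide to give the ynolate (oxenoid oxidation of a metal acetylide, the known route from 1-alkynes to siloxyalkynes), the bulky silyl triflate captures it on oxygen, and the monolithium acetylide is kept cold so that it does not disproportionate.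

Step 9
Reactants: 21 (5E)-6-Ar-8-diazo-2,11-dimethyldodeca-2,5,10-trien-7-one; 25 (triisopropylsilyloxy)acetylene
Product: 30 5-Ar-4,6-bis(3-methylbut-2-enyl)-3-(triisopropylsilyloxy)phenol, via vinylketene 26 (not isolated), via cyclobutenone 27 (not isolated), via dienylketene 28 (not isolated), via cyclohexadienone 29 (not isolated)
Conditions: hν (300 nm, Pyrex), 25 (2 equiv), ClCH2CH2Cl, rt; then 80 °C in the dark
Reagents that add atoms: none
Why: Light expels N2 from 21 and the 1-arylalkenyl group shifts from the carbonyl carbon to the former diazo carbon (photochemical Wolff rearrangement, new C6'–C1' bond) to give vinylketene 26. The oxygen-polarised alkyne 25 then adds its CH terminus to the ketene carbonyl carbon and its C–OSi terminus to the ketene α-carbon in a regiospecific [2+2] cycloaddition (C3'–C4' and C5'–C6' bonds), giving the 4-alkenylcyclobutenone 27. Between rt and 80 °C 27 opens reversibly by 4π electrocyclic cleavage to dienylketene 28, and the isomer with the alkenyl arm cis to the ketenyl group closes the six-membered ring by thermal 6π electrocyclisation between the ketene carbon and the alkene CH (C2'–C3' bond), after which dienone 29 tautomerises to phenol 30. This is the diazo ketone form of the Danheiser benzannulation with a siloxyalkyne, a reaction type known to give resorcinol monosilyl ethers. No stereocentre is formed; the step needs regiocontrol in the [2+2], which the donor oxygen of 25 secures, and a free path to the 6π closure, which the E geometry of 21 secures by holding the CH2 of the C2' chain trans to the ketene, where it can neither quench the ketene by a 1,5-hydrogen shift nor sit inside the closing triene. Every ring carbon takes its substituent from the acyclic partners, and C4' keeps the alkyne hydrogen.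

Step 10
Reactants: 30 5-Ar-4,6-bis(3-methylbut-2-enyl)-3-(triisopropylsilyloxy)phenol
Product: 31 5-Ar-4,6-bis(3-methylbut-2-enyl)benzene-1,3-diol
Conditions: Bu4NF·3H2O, THF, 0 °C
Reagents that add atoms: none
Why: Fluoride cleaves the aryl Si–O bond (desilylation) far faster than it touches the MOM acetal or the alkenes.

Step 11
Reactants: 31 5-Ar-4,6-bis(3-methylbut-2-enyl)benzene-1,3-diol
Product: 32 5-[6-hydroxy-7-(3-methylbut-2-enyl)benzofuran-2-yl]-4,6-bis(3-methylbut-2-enyl)benzene-1,3-diol (target)
Conditions: 3 M aq. HCl, MeOH, rt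
Reagents that add atoms: none
Why: Acid-catalysed acetal exchange with methanol (MOM cleavage) should release the last phenol, dilute acid at room temperature being chosen so that protonation of the prenyl double bonds and chroman formation stay slower than acetal hydrolysis.

**Compound list**

1 | benzofuran-6-ol | Oc1ccc2ccoc2c1 | starting material
2 | 6-(methoxymethoxy)benzofuran | COCOc1ccc2ccoc2c1 | intermediate
3 | prenyl bromide (1-bromo-3-methylbut-2-ene) | CC(C)=CCBr | starting material
4 | [6-(methoxymethoxy)benzofuran-2-yl]lithium | [Li]c1cc2ccc(OCOC)cc2o1 | intermediate (not isolated)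
5 | [6-(methoxymethoxy)benzofuran-2-yl]trimethylsilane | C[Si](C)(C)c1cc2ccc(OCOC)cc2o1 | intermediate (not isolated)
6 | [6-(methoxymethoxy)-2-(trimethylsilyl)benzofuran-7-yl]lithium | [Li]c1c(OCOC)ccc2cc([Si](C)(C)C)oc12 | intermediate (not isolated)
7 | [6-(methoxymethoxy)-2-(trimethylsilyl)benzofuran-7-yl]copper | [Cu]c1c(OCOC)ccc2cc([Si](C)(C)C)oc12 | intermediate (not isolated)
8 | [6-(methoxymethoxy)-7-(3-methylbut-2-enyl)benzofuran-2-yl]trimethylsilane | C[Si](C)(C)c1cc2ccc(OCOC)c(CC=C(C)C)c2o1 | intermediate
9 | 6-(methoxymethoxy)-7-(3-methylbut-2-enyl)benzofuran | COCOc1ccc2ccoc2c1CC=C(C)C | intermediate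
10 | 5-bromo-2-methylpent-2-ene | CC(C)=CCCBr | starting material
11 | 1,4-dimethylpiperazine-2,3-dione | CN1CCN(C)C(=O)C1=O | starting material
12 | (4-methylpent-3-enyl)magnesium bromide | CC(C)=CCC[Mg]Br | intermediate (not isolated)
13 | bis(bromomagnesium) 1,4-dimethyl-2,3-bis(4-methylpent-3-enyl)piperazine-2,3-diolate (mixture of diastereomers) | CN1CCN(C)C(CCC=C(C)C)(O[Mg]Br)C1(CCC=C(C)C)O[Mg]Br | intermediate (not isolated)
14 | 2,11-dimethyldodeca-2,10-diene-6,7-dione | CC(C)=CCCC(=O)C(=O)CCC=C(C)C | intermediate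
15 | [6-(methoxymethoxy)-7-(3-methylbut-2-enyl)benzofuran-2-yl]lithium | [Li]c1cc2ccc(OCOC)c(CC=C(C)C)c2o1 | intermediate (not isolated)
16 | 6-hydroxy-6-[6-(methoxymethoxy)-7-(3-methylbut-2-enyl)benzofuran-2-yl]-2,11-dimethyldodeca-2,10-dien-7-one (racemic) | CC(C)=CCCC(O)(C(=O)CCC=C(C)C)c1cc2ccc(OCOC)c(CC=C(C)C)c2o1 | intermediate
17 | triethylammonium salt of the N-(methoxycarbonyl)sulfamate ester of 16 (racemic) | COC(=O)[N-]S(=O)(=O)OC(CCC=C(C)C)(C(=O)CCC=C(C)C)c1cc2ccc(OCOC)c(CC=C(C)C)c2o1.CC[NH+](CC)CC | intermediate (not isolated)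
18 | (5E)-6-[6-(methoxymethoxy)-7-(3-methylbut-2-enyl)benzofuran-2-yl]-2,11-dimethyldodeca-2,5,10-trien-7-one | CC(C)=CC/C=C(/C(=O)CCC=C(C)C)c1cc2ccc(OCOC)c(CC=C(C)C)c2o1 | intermediate
19 | lithium C7–C8 enolate of 18 (5Z, enolate geometry not assigned) | [Li]OC(=CCC=C(C)C)/C(=C/CC=C(C)C)c1cc2ccc(OCOC)c(CC=C(C)C)c2o1 | intermediate (not isolated)
20 | (5E)-6-Ar-2,11-dimethyl-8-(trifluoroacetyl)dodeca-2,5,10-trien-7-one (racemic at C8) | CC(C)=CCC(C(=O)C(F)(F)F)C(=O)/C(=C/CC=C(C)C)c1cc2ccc(OCOC)c(CC=C(C)C)c2o1 | intermediate (not isolated)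
21 | (5E)-8-diazo-6-[6-(methoxymethoxy)-7-(3-methylbut-2-enyl)benzofuran-2-yl]-2,11-dimethyldodeca-2,5,10-trien-7-one | CC(C)=CCC(=[N+]=[N-])C(=O)/C(=C/CC=C(C)C)c1cc2ccc(OCOC)c(CC=C(C)C)c2o1 | intermediate (key-step precursor)
22 | acetylene | C#C | starting material
23 | ethynyllithium | [Li]C#C | intermediate (not isolated)
24 | lithium ethynolate | [Li]OC#C | intermediate (not isolated)
25 | (triisopropylsilyloxy)acetylene | C#CO[Si](C(C)C)(C(C)C)C(C)C | intermediate (key-step partner)
26 | (3Z)-3-Ar-7-methyl-2-(3-methylbut-2-enyl)octa-1,3,6-trien-1-one (vinylketene) | O=C=C(CC=C(C)C)/C(=C/CC=C(C)C)c1cc2ccc(OCOC)c(CC=C(C)C)c2o1 | intermediate (not isolated)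
27 | 4-[(1Z)-1-Ar-5-methylhexa-1,4-dienyl]-4-(3-methylbut-2-enyl)-3-(triisopropylsilyloxy)cyclobut-2-en-1-one (racemic) | O=C1C=C(O[Si](C(C)C)(C(C)C)C(C)C)C1(CC=C(C)C)/C(=C/CC=C(C)C)c1cc2ccc(OCOC)c(CC=C(C)C)c2o1 | intermediate (not isolated)
28 | (3E,5Z)-5-Ar-9-methyl-4-(3-methylbut-2-enyl)-3-(triisopropylsilyloxy)deca-1,3,5,8-tetraen-1-one (dienylketene) | O=C=C/C(O[Si](C(C)C)(C(C)C)C(C)C)=C(CC=C(C)C)\C(=C\CC=C(C)C)c1cc2ccc(OCOC)c(CC=C(C)C)c2o1 | intermediate (not isolated)
29 | 5-Ar-4,6-bis(3-methylbut-2-enyl)-3-(triisopropylsilyloxy)cyclohexa-2,4-dien-1-one (racemic) | O=C1C=C(O[Si](C(C)C)(C(C)C)C(C)C)C(CC=C(C)C)=C(c2cc3ccc(OCOC)c(CC=C(C)C)c3o2)C1CC=C(C)C | intermediate (not isolated)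
30 | 5-[6-(methoxymethoxy)-7-(3-methylbut-2-enyl)benzofuran-2-yl]-4,6-bis(3-methylbut-2-enyl)-3-(triisopropylsilyloxy)phenol | CC(C)=CCc1c(O)cc(O[Si](C(C)C)(C(C)C)C(C)C)c(CC=C(C)C)c1-c1cc2ccc(OCOC)c(CC=C(C)C)c2o1 | intermediate (key-step product)
31 | 5-[6-(methoxymethoxy)-7-(3-methylbut-2-enyl)benzofuran-2-yl]-4,6-bis(3-methylbut-2-enyl)benzene-1,3-diol | CC(C)=CCc1c(O)cc(O)c(CC=C(C)C)c1-c1cc2ccc(OCOC)c(CC=C(C)C)c2o1 | intermediate
32 | 5-[6-hydroxy-7-(3-methylbut-2-enyl)benzofuran-2-yl]-4,6-bis(3-methylbut-2-enyl)benzene-1,3-diol | CC(C)=CCc1c(O)cc(O)c(CC=C(C)C)c1-c1cc2ccc(O)c(CC=C(C)C)c2o1 | target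

**Step count**

Total steps: 11. Longest linear sequence: 9 steps (1, 2, 3, 5, 6, 7, 9, 10, 11).

**Steps most likely to fail**

1. Step 9 (key step).
   - What may go wrong: the diazo ketone is acyclic and substituted on the diazo carbon, so after loss of N2 it may react from its s-E conformer through a free acyl carbene. A 1,2-hydride shift from the C9 methylene (to a cross-conjugated dienone) would then compete with the alkenyl shift. The benzofuranyl enone chromophore may also isomerise E to Z under the light, after which the Z vinylketene is drained by a 1,5-hydrogen shift.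
   - Fallback: generate the same vinylketene thermally, with neither a carbene nor light. It sets out from 10 and 9 and comes back at 30.
   - Bromide 10 is alkylated with the ethylenediamine complex of LiC≡CH in DMSO to give 6-methylhept-5-en-1-yne F1. n-BuLi converts it into (6-methylhept-5-en-1-ynyl)lithium F2, which ethyl chloroformate acylates to ethyl 7-methyloct-6-en-2-ynoate F3.
   - Lithio compound 15, made from 9 as in step 5, is treated with CuBr·SMe2 to give the monovalent copper reagent [6-(methoxymethoxy)-7-(3-methylbut-2-enyl)benzofuran-2-yl]copper F4. This should add syn across F3 at –78 °C to the alkenylcopper ethyl (2Z)-3-Ar-2-cuprio-7-methylocta-2,6-dienoate F5, and prenyl bromide 3 then gives ethyl (2E)-3-Ar-7-methyl-2-(3-methylbut-2-enyl)octa-2,6-dienoate F6.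
   - LiOH in aqueous THF/MeOH gives (2E)-3-Ar-7-methyl-2-(3-methylbut-2-enyl)octa-2,6-dienoic acid F7, and 1-chloro-N,N,2-trimethylprop-1-en-1-amine gives (2E)-3-Ar-7-methyl-2-(3-methylbut-2-enyl)octa-2,6-dienoyl chloride F8 without free HCl.
   - Heating F8 with Et3N and 25 in toluene at 80 °C should give vinylketene 26 by 1,4-dehydrochlorination (the C4 methylene is cis to the acyl chloride). 26 then passes through 27, 28 and 29 to 30 as in step 9.

2. Step 6.
   - What may go wrong: E selectivity in the elimination may be incomplete. The sulfamate may also ionise to a cation at C6 that the C10=C11 double bond captures with five-membered ring formation.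
   - Fallback: stereodefined cross-coupling instead of addition and dehydration. It sets out from 14 and 9 and comes back at 18.
   - Diketone 14 is enolised with KN(SiMe3)2 (THF, –78 °C) to potassium (5Z)-2,11-dimethyl-7-oxododeca-2,5,10-trien-6-olate F9 and sulfonylated on oxygen with PhNTf2 to (5Z)-2,11-dimethyl-7-oxododeca-2,5,10-trien-6-yl trifluoromethanesulfonate F10, the C4 chain being expected trans to the acyl group.
   - Lithio compound 15 (from 9) is transmetallated with ZnCl2 to chloro[6-(methoxymethoxy)-7-(3-methylbut-2-enyl)benzofuran-2-yl]zinc F11. Negishi coupling of F10 with F11 under Pd(PPh3)4 (zerovalent palladium, THF, rt) should give 18 with retention of the double-bond geometry and without a cationic intermediate.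

3. Step 7.
   - What may go wrong: deprotonation at the doubly allylic C4 methylene, or equilibration of the kinetic C8 enolate to the extended C4 dienolate, would lead to acylation at C4 or to migration of the skipped double bonds into conjugation.
   - Fallback: diazo transfer before the C5=C6 bond exists. It sets out from 16 and comes back at 21.
   - In ketol 16, C8 is the only enolisable carbon. LiN(SiMe3)2 (2.2 equiv, THF, –78 °C) gives the dilithium C6-alkoxide C7-enolate of 16 F12, and CF3CO2CH2CF3 acylates it at C8 to 6-Ar-6-hydroxy-2,11-dimethyl-8-(trifluoroacetyl)dodeca-2,10-dien-7-one F13 (an O-trifluoroacetate, if formed, is lost on work-up).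
   - MsN3/Et3N in MeCN then gives 6-Ar-8-diazo-6-hydroxy-2,11-dimethyldodeca-2,10-dien-7-one F14. Burgess reagent converts F14, through the triethylammonium N-(methoxycarbonyl)sulfamate ester of F14 F15, into 21.

Further compounds
F1 | step 9 | 6-methylhept-5-en-1-yne | C#CCCC=C(C)C
F2 | step 9 | (6-methylhept-5-en-1-ynyl)lithium | [Li]C#CCCC=C(C)C
F3 | step 9 | ethyl 7-methyloct-6-en-2-ynoate | CCOC(=O)C#CCCC=C(C)C
F4 | step 9 | [6-(methoxymethoxy)-7-(3-methylbut-2-enyl)benzofuran-2-yl]copper | [Cu]c1cc2ccc(OCOC)c(CC=C(C)C)c2o1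
F5 | step 9 | ethyl (2Z)-3-Ar-2-cuprio-7-methylocta-2,6-dienoate | CCOC(=O)/C([Cu])=C(\CCC=C(C)C)c1cc2ccc(OCOC)c(CC=C(C)C)c2o1
F6 | step 9 | ethyl (2E)-3-Ar-7-methyl-2-(3-methylbut-2-enyl)octa-2,6-dienoate | CCOC(=O)/C(CC=C(C)C)=C(\CCC=C(C)C)c1cc2ccc(OCOC)c(CC=C(C)C)c2o1
F7 | step 9 | (2E)-3-Ar-7-methyl-2-(3-methylbut-2-enyl)octa-2,6-dienoic acid | OC(=O)/C(CC=C(C)C)=C(\CCC=C(C)C)c1cc2ccc(OCOC)c(CC=C(C)C)c2o1
F8 | step 9 | (2E)-3-Ar-7-methyl-2-(3-methylbut-2-enyl)octa-2,6-dienoyl chloride | ClC(=O)/C(CC=C(C)C)=C(\CCC=C(C)C)c1cc2ccc(OCOC)c(CC=C(C)C)c2o1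
F9 | step 6 | potassium (5Z)-2,11-dimethyl-7-oxododeca-2,5,10-trien-6-olate | CC(C)=CC/C=C(\O[K])C(=O)CCC=C(C)C
F10 | step 6 | (5Z)-2,11-dimethyl-7-oxododeca-2,5,10-trien-6-yl trifluoromethanesulfonate | CC(C)=CC/C=C(\OS(=O)(=O)C(F)(F)F)C(=O)CCC=C(C)C
F11 | step 6 | chloro[6-(methoxymethoxy)-7-(3-methylbut-2-enyl)benzofuran-2-yl]zinc | Cl[Zn]c1cc2ccc(OCOC)c(CC=C(C)C)c2o1
F12 | step 7 | dilithium C6-alkoxide C7-enolate of 16 | [Li]OC(=CCC=C(C)C)C(O[Li])(CCC=C(C)C)c1cc2ccc(OCOC)c(CC=C(C)C)c2o1
F13 | step 7 | 6-Ar-6-hydroxy-2,11-dimethyl-8-(trifluoroacetyl)dodeca-2,10-dien-7-one | CC(C)=CCCC(O)(C(=O)C(CC=C(C)C)C(=O)C(F)(F)F)c1cc2ccc(OCOC)c(CC=C(C)C)c2o1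
F14 | step 7 | 6-Ar-8-diazo-6-hydroxy-2,11-dimethyldodeca-2,10-dien-7-one | CC(C)=CCCC(O)(C(=O)C(=[N+]=[N-])CC=C(C)C)c1cc2ccc(OCOC)c(CC=C(C)C)c2o1
F15 | step 7 | triethylammonium N-(methoxycarbonyl)sulfamate ester of F14 | COC(=O)[N-]S(=O)(=O)OC(CCC=C(C)C)(C(=O)C(=[N+]=[N-])CC=C(C)C)c1cc2ccc(OCOC)c(CC=C(C)C)c2o1.CC[NH+](CC)CC
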